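**Retrosynthetic overview**
1. The last C–C bond made is C4–C5 of the side chain. The (Z)-trisubstituted alkene is disconnected by an iodine-triggered 1,2-metallate shift (alkyl group moves from boron to carbon, Zweifel type). This gives a C11 homoallyl pinacol boronate (ring half) and a C24 (E)-alkenyl metal (tail half).
2. The tail half comes from a C23 terminal alkyne and AlMe3 by methylalumination. The alkyne comes from the propyne dianion and a C20 primary bromide.
3. The C20 chain is built from 3-methylbut-1-ene by three identical hydroboration/alkyl–alkyl Suzuki cycles with one chiral C5 bromide. That bromide comes from (E)-1,4-dibromobut-2-ene by Cu-catalysed SN2′ methylation, and it sets all three chain stereocentres.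
4. The only ring is made first in its own branch, by an enantioselective isoprene/acrolein cycloaddition that sets the ring stereocentre. The sequence then runs CHO → C≡CH → 2-substituted butadiene (ethylene enyne metathesis) → 4,3-hydroboration.

Assumption: the SMILES is read literally (ring centre R, side-chain alkene Z, the three chain CH(CH3) centres all S). In steps 1 and 7 the ligand or catalyst enantiomer is defined by the product configuration it has to give.

**Step 1**
Reactants: 1 (E)-1,4-dibromobut-2-ene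
Product: 2 (R)-4-bromo-3-methylbut-1-ene
Conditions: MeMgBr (1.1 equiv), CuBr·SMe2 (1 mol %), Taniaphos = 1-[α-(dimethylamino)-2-(diphenylphosphino)benzyl]-2-(diphenylphosphino)ferrocene (1.2 mol %, enantiomer giving (R)-2), CH2Cl2, −75 °C
Reagents that add atoms: methylmagnesium bromide, C[Mg]Br
Why: Copper-catalysed asymmetric allylic alkylation (SN2′), in which the chiral copper–diphosphine complex delivers methyl to one face of the γ-carbon and so sets the stereocentre (about 95 % ee expected from related (E)-allyl bromides), while the second C–Br bond is no longer allylic and survives.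

**Step 2**
Reactants: 3 3-methylbut-1-ene; 2 (R)-4-bromo-3-methylbut-1-ene
Product: 5 (S)-3,7-dimethyloct-1-ene, via B-(3-methylbutyl)-9-BBN 4 (not isolated)
Conditions: 9-BBN-H (1.0 equiv B–H), THF, 0 °C to rt; then 2 (1.0 equiv), Pd(OAc)2 (4 mol %), PCy3 (8 mol %), K3PO4·H2O (1.2 equiv), THF, rt to 40 °C
Reagents that add atoms: 9-borabicyclo[3.3.1]nonane, [H]B1C2CCCC1CCC2 (its atoms end in 4 only)
Why: Anti-Markovnikov hydroboration followed by Pd/PCy3 alkyl–alkyl Suzuki–Miyaura coupling, whose SN2-type oxidative addition takes place at CH2Br and leaves the adjacent stereocentre of 2 untouched.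

**Step 3**
Reactants: 5 (S)-3,7-dimethyloct-1-ene; 2 (R)-4-bromo-3-methylbut-1-ene
Product: 7 (3S,7S)-3,7,11-trimethyldodec-1-ene, via B-alkyl-9-BBN adduct 6 (not isolated)
Conditions: 9-BBN-H (1.0 equiv B–H), THF, 0 °C to rt; then 2 (1.3 equiv), Pd(OAc)2 (4 mol %), PCy3 (8 mol %), K3PO4·H2O (1.2 equiv), THF, rt to 40 °C
Reagents that add atoms: 9-borabicyclo[3.3.1]nonane, [H]B1C2CCCC1CCC2 (its atoms end in 6 only)
Why: Same hydroboration/alkyl–alkyl Suzuki–Miyaura cycle, in which the new stereocentre arrives ready-made with 2 and three CH2 groups now separate it from the old one.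

**Step 4**
Reactants: 7 (3S,7S)-3,7,11-trimethyldodec-1-ene; 2 (R)-4-bromo-3-methylbut-1-ene
Product: 9 (3S,7S,11S)-3,7,11,15-tetramethylhexadec-1-ene, via B-alkyl-9-BBN adduct 8 (not isolated)
Conditions: 9-BBN-H (1.0 equiv B–H), THF, 0 °C to rt; then 2 (1.3 equiv), Pd(OAc)2 (4 mol %), PCy3 (8 mol %), K3PO4·H2O (1.2 equiv), THF, rt to 40 °C
Reagents that add atoms: 9-borabicyclo[3.3.1]nonane, [H]B1C2CCCC1CCC2 (its atoms end in 8 only)
Why: Third hydroboration/alkyl–alkyl Suzuki–Miyaura cycle, which brings in the third stereocentre with 2 (three uses of 95 % ee material give about 93 % of the all-S isomer).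

**Step 5**
Reactants: 9 (3S,7S,11S)-3,7,11,15-tetramethylhexadec-1-ene
Product: 10 (3S,7S,11S)-1-bromo-3,7,11,15-tetramethylhexadecane
Conditions: HBr (satd. in toluene), AIBN (5 mol %), 0 °C
Reagents that add atoms: hydrogen bromide, Br
Why: Radical-chain (Kharasch) anti-Markovnikov hydrobromination puts bromine on the terminal carbon and touches no stereocentre.

**Step 6**
Reactants: 11 propyne; 10 (3S,7S,11S)-1-bromo-3,7,11,15-tetramethylhexadecane
Product: 14 (6S,10S,14S)-6,10,14,18-tetramethylnonadec-1-yne, via 1,3-dilithiopropyne 12 (not isolated), via lithium acetylide 13 (not isolated)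
Conditions: 11 (1.5 equiv), n-BuLi (2.05 equiv per 11), TMEDA, Et2O/hexane, −78 °C to rt; then 10, THF, −78 °C to rt; H2O quench
Reagents that add atoms: n-butyllithium, [Li]CCCC (lithium in 12 and 13 only)
Why: SN2 alkylation of the propyne dianion occurs at the more reactive sp3 carbanion, so protonation of the remaining acetylide gives the terminal alkyne with three CH2 groups between C≡C and the first stereocentre.

**Step 7**
Reactants: 15 isoprene; 16 acrolein
Product: 17 (R)-4-methylcyclohex-3-ene-1-carbaldehyde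
Conditions: 5-benzyl-2,2,3-trimethylimidazolidin-4-one·HCl (20 mol %, enantiomer giving (R)-17), MeNO2/H2O 95:5, rt
Reagents that add atoms: none
Why: Iminium-catalysed enantioselective Diels–Alder reaction forms the ring with "para" regiochemistry, and the benzyl group of the catalyst shields one face of the iminium ion and so sets the ring stereocentre (about 90 % ee for this diene/enal pair).

**Step 8**
Reactants: 17 (R)-4-methylcyclohex-3-ene-1-carbaldehyde
Product: 18 (R)-4-ethynyl-1-methylcyclohex-1-ene
Conditions: dimethyl (1-diazo-2-oxopropyl)phosphonate (1.2 equiv), K2CO3 (2 equiv), MeOH, 0 °C to rt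
Reagents that add atoms: dimethyl (1-diazo-2-oxopropyl)phosphonate, COP(=O)(OC)C(=[N+]=[N-])C(C)=O
Why: Ohira–Bestmann (Seyferth–Gilbert) homologation, in which the diazoalkene loses N2 and the alkylidene carbene undergoes a 1,2-hydrogen shift to the alkyne, while the mild base at 0 °C keeps the α-stereocentre intact.

**Step 9**
Reactants: 18 (R)-4-ethynyl-1-methylcyclohex-1-ene; 19 ethylene
Product: 20 (R)-4-(buta-1,3-dien-2-yl)-1-methylcyclohex-1-ene
Conditions: 19 (1 atm), second-generation Grubbs catalyst (5 mol %), CH2Cl2, rt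
Reagents that add atoms: none
Why: Ruthenium-catalysed enyne cross-metathesis with ethylene turns a terminal alkyne into the 2-substituted 1,3-diene, and the trisubstituted ring alkene and the stereocentre are inert.

**Step 10**
Reactants: 20 (R)-4-(buta-1,3-dien-2-yl)-1-methylcyclohex-1-ene
Product: 21 4,4,5,5-tetramethyl-2-{3-[(1R)-4-methylcyclohex-3-en-1-yl]but-3-en-1-yl}-1,3,2-dioxaborolane
Conditions: HBpin (1.1 equiv), [Ir(cod)Cl]2 (1.5 mol %), dppe (3 mol %), CH2Cl2, rt
Reagents that add atoms: pinacolborane, [H]B1OC(C)(C)C(C)(C)O1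
Why: Iridium-catalysed 4,3-selective hydroboration of a 2-substituted 1,3-diene puts boron on the unsubstituted vinyl terminus, which gives the homoallyl boronate and keeps the 1,1-disubstituted and ring alkenes.

**Step 11**
Reactants: 14 (6S,10S,14S)-6,10,14,18-tetramethylnonadec-1-yne; 21 4,4,5,5-tetramethyl-2-{3-[(1R)-4-methylcyclohex-3-en-1-yl]but-3-en-1-yl}-1,3,2-dioxaborolane
Product: 25 (4R)-1-methyl-4-[(5Z,10S,14S,18S)-6,10,14,18,22-pentamethyltricosa-1,5-dien-2-yl]cyclohex-1-ene, via alkenyldimethylalane 22 (not isolated), via sodium boronate complex 23 (not isolated), via anti beta-iodo boronic ester 24 (not isolated)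
Conditions: 14, AlMe3 (2.0 equiv), Cp2ZrCl2 (20 mol %), CH2Cl2, 0 °C to rt; volatiles removed in vacuo; THF, 21 (1.0 equiv), dry NaOMe (1.05 equiv), −78 to 0 °C; I2 (1.3 equiv) in THF, −78 °C; NaOMe (3 equiv) in MeOH, −78 °C to rt
Reagents that add atoms: trimethylaluminium, C[Al](C)C; sodium methoxide, [Na+].[O-]C (sodium in 23 only); iodine, [I][I] (iodine in 24 only)
Why: Proposed new method: an alkoxide-triggered aluminium-to-boron alkenyl transfer that feeds a Zweifel-type 1,2-metallate shift straight from the carboalumination mixture; syn-methylalumination gives (E)-22 with Al cis to the new methyl group, methoxide converts it into an alkenyl(methoxy)aluminate that hands its sp2 carbon to the empty orbital of 21 while the weakly Lewis acidic Me2AlOMe left behind cannot take it back, iodine then forms the iodonium ion of 23, the primary alkyl group shifts from boron to the neighbouring carbon anti to iodine (24), and methoxide-induced anti B/I elimination inverts the alkene geometry so that the (E)-alkenyl metal ends as the (Z)-alkene with no stereocentre touched; the closest known reactions are the Negishi carboalumination with Al-to-B exchange onto alkoxyboranes and the Zweifel olefination of boronates made from alkenyllithiums.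

**Compound list**
1 | (E)-1,4-dibromobut-2-ene | BrC/C=C/CBr | starting material
2 | (R)-4-bromo-3-methylbut-1-ene | C=C[C@@H](C)CBr | intermediate
3 | 3-methylbut-1-ene | C=CC(C)C | starting material
4 | 9-(3-methylbutyl)-9-borabicyclo[3.3.1]nonane | CC(C)CCB1C2CCCC1CCC2 | intermediate
5 | (S)-3,7-dimethyloct-1-ene | C=C[C@@H](C)CCCC(C)C | intermediate
6 | 9-[(3R)-3,7-dimethyloctyl]-9-borabicyclo[3.3.1]nonane (same spatial arrangement as 5; the descriptor changes because boron ranks below carbon) | B1(CC[C@@H](C)CCCC(C)C)C2CCCC1CCC2 | intermediate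
7 | (3S,7S)-3,7,11-trimethyldodec-1-ene | C=C[C@@H](C)CCC[C@@H](C)CCCC(C)C | intermediate
8 | 9-[(3R,7S)-3,7,11-trimethyldodecyl]-9-borabicyclo[3.3.1]nonane (same spatial arrangement as 7) | B1(CC[C@@H](C)CCC[C@@H](C)CCCC(C)C)C2CCCC1CCC2 | intermediate
9 | (3S,7S,11S)-3,7,11,15-tetramethylhexadec-1-ene | C=C[C@@H](C)CCC[C@@H](C)CCC[C@@H](C)CCCC(C)C | intermediate
10 | (3S,7S,11S)-1-bromo-3,7,11,15-tetramethylhexadecane | BrCC[C@@H](C)CCC[C@@H](C)CCC[C@@H](C)CCCC(C)C | intermediate
11 | propyne | CC#C | starting material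
12 | 1,3-dilithiopropyne | [Li]CC#C[Li] | intermediate
13 | lithium (6S,10S,14S)-6,10,14,18-tetramethylnonadec-1-yn-1-ide | [Li]C#CCCC[C@@H](C)CCC[C@@H](C)CCC[C@@H](C)CCCC(C)C | intermediate
14 | (6S,10S,14S)-6,10,14,18-tetramethylnonadec-1-yne | C#CCCC[C@@H](C)CCC[C@@H](C)CCC[C@@H](C)CCCC(C)C | intermediate
15 | isoprene (2-methylbuta-1,3-diene) | C=CC(C)=C | starting material
16 | acrolein (prop-2-enal) | C=CC=O | starting material
17 | (R)-4-methylcyclohex-3-ene-1-carbaldehyde | O=C[C@H]1CC=C(C)CC1 | intermediate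
18 | (R)-4-ethynyl-1-methylcyclohex-1-ene | C#C[C@H]1CC=C(C)CC1 | intermediate
19 | ethylene | C=C | starting material
20 | (R)-4-(buta-1,3-dien-2-yl)-1-methylcyclohex-1-ene | C=CC(=C)[C@H]1CC=C(C)CC1 | intermediate
21 | 4,4,5,5-tetramethyl-2-{3-[(1R)-4-methylcyclohex-3-en-1-yl]but-3-en-1-yl}-1,3,2-dioxaborolane | C=C(CCB1OC(C)(C)C(C)(C)O1)[C@H]1CC=C(C)CC1 | intermediate
22 | dimethyl[(1E,6S,10S,14S)-2,6,10,14,18-pentamethylnonadec-1-en-1-yl]alane | C[Al](C)/C=C(\C)CCC[C@@H](C)CCC[C@@H](C)CCC[C@@H](C)CCCC(C)C | intermediate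
23 | sodium boronate complex of 21 carrying the (E)-alkenyl group of 22 on boron | [Na+].C=C(CC[B-]1(OC(C)(C)C(C)(C)O1)/C=C(\C)CCC[C@@H](C)CCC[C@@H](C)CCC[C@@H](C)CCCC(C)C)[C@H]2CC=C(C)CC2 | intermediate
24 | β-iodoalkyl pinacol boronate, anti adduct (Bpin on side-chain C5, iodine and methyl on C6; one of the two face isomers is drawn, the other has both new centres inverted and gives the same alkene) | C=C(CC[C@H](B1OC(C)(C)C(C)(C)O1)[C@@](C)(I)CCC[C@@H](C)CCC[C@@H](C)CCC[C@@H](C)CCCC(C)C)[C@H]1CC=C(C)CC1 | intermediate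
25 | (4R)-1-methyl-4-[(5Z,10S,14S,18S)-6,10,14,18,22-pentamethyltricosa-1,5-dien-2-yl]cyclohex-1-ene | C=C(CC/C=C(/C)CCC[C@@H](C)CCC[C@@H](C)CCC[C@@H](C)CCCC(C)C)[C@H]1CC=C(C)CC1 | target

**Step count**
Total step count: 11.
Longest linear sequence: 7 (steps 1, 2, 3, 4, 5, 6, 11).

**Steps most likely to fail**

Step 11 (the proposed new step).
- Risks: the aluminate may transfer methyl instead of alkenyl. The transfer to boron may be incomplete, in which case iodine simply iodinates the alane.
- Fallback (known chemistry, one step more): it sets out from 14 (with 21) and comes back at 24 and then 25. The carboalumination mixture from 14 is quenched with I2, and the alkenyl iodide (1E,6S,10S,14S)-1-iodo-2,6,10,14,18-pentamethylnonadec-1-ene F1 is isolated. Treatment with t-BuLi (2 equiv, Et2O, −78 °C) gives [(1E,6S,10S,14S)-2,6,10,14,18-pentamethylnonadec-1-en-1-yl]lithium F2. Addition of 21 gives the lithium boronate complex F3. I2 followed by NaOMe/MeOH (classical Zweifel olefination) then leads through 24 to 25.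

Step 2 (the same coupling recurs in steps 3 and 4).
- Risks: the bromide 2 is β-branched and homoallylic, so oxidative addition is slow. The alkylpalladium species can also lose isoprene by β-hydride elimination.
- Fallback (polarity reversed, so the branched partner becomes the nucleophile): it sets out from 3 and 2 and comes back at 5. Radical HBr addition to 3 gives 1-bromo-3-methylbutane F4. Bromide 2 and Mg (THF, kept at or below 0 °C) give (R)-(2-methylbut-3-en-1-yl)magnesium bromide F5. Li2CuCl4-catalysed Grignard–alkyl bromide coupling (THF, −20 to 0 °C) then gives 5.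
- Later rounds run the same way. From 5, (S)-1-bromo-3,7-dimethyloctane F6 leads to 7. From 7, (3S,7S)-1-bromo-3,7,11-trimethyldodecane F7 leads to 9. Each round costs one extra step.

Step 10.
- Risks: 1,4-addition or attack at the 1,1-disubstituted end of the diene would give allyl boronates instead of 21.
- Fallback (regiochemistry fixed by 1,2-shifts instead of catalyst control, one step more): it sets out from 18, leaves out 19 and 20, and comes back at 21. α-Selective hydroalumination of 18 (DIBAL-H, Ni(dppp)Cl2 3 mol %, THF) gives diisobutyl{1-[(1R)-4-methylcyclohex-3-en-1-yl]ethenyl}alane F8. This is trapped with 2-methoxy-4,4,5,5-tetramethyl-1,3,2-dioxaborolane to give 4,4,5,5-tetramethyl-2-{1-[(1R)-4-methylcyclohex-3-en-1-yl]ethenyl}-1,3,2-dioxaborolane F9. One Matteson homologation (BrCH2Cl, n-BuLi, THF, −78 °C to rt) gives 4,4,5,5-tetramethyl-2-{2-[(1R)-4-methylcyclohex-3-en-1-yl]prop-2-en-1-yl}-1,3,2-dioxaborolane F10. A second identical homologation gives 21.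

**Further compounds**
F1 | step 11 | (1E,6S,10S,14S)-1-iodo-2,6,10,14,18-pentamethylnonadec-1-ene | I/C=C(\C)CCC[C@@H](C)CCC[C@@H](C)CCC[C@@H](C)CCCC(C)C
F2 | step 11 | [(1E,6S,10S,14S)-2,6,10,14,18-pentamethylnonadec-1-en-1-yl]lithium | [Li]/C=C(\C)CCC[C@@H](C)CCC[C@@H](C)CCC[C@@H](C)CCCC(C)C
F3 | step 11 | lithium boronate complex of 21 carrying the (E)-alkenyl group of F2 on boron | [Li+].C=C(CC[B-]1(OC(C)(C)C(C)(C)O1)/C=C(\C)CCC[C@@H](C)CCC[C@@H](C)CCC[C@@H](C)CCCC(C)C)[C@H]2CC=C(C)CC2
F4 | step 2 | 1-bromo-3-methylbutane | CC(C)CCBr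
F5 | step 2 | (R)-(2-methylbut-3-en-1-yl)magnesium bromide | C=C[C@@H](C)C[Mg]Br
F6 | step 2 | (S)-1-bromo-3,7-dimethyloctane | BrCC[C@@H](C)CCCC(C)C
F7 | step 2 | (3S,7S)-1-bromo-3,7,11-trimethyldodecane | BrCC[C@@H](C)CCC[C@@H](C)CCCC(C)C
F8 | step 10 | diisobutyl{1-[(1R)-4-methylcyclohex-3-en-1-yl]ethenyl}alane | C=C([Al](CC(C)C)CC(C)C)[C@H]1CC=C(C)CC1
F9 | step 10 | 4,4,5,5-tetramethyl-2-{1-[(1R)-4-methylcyclohex-3-en-1-yl]ethenyl}-1,3,2-dioxaborolane | C=C(B1OC(C)(C)C(C)(C)O1)[C@H]1CC=C(C)CC1
F10 | step 10 | 4,4,5,5-tetramethyl-2-{2-[(1R)-4-methylcyclohex-3-en-1-yl]prop-2-en-1-yl}-1,3,2-dioxaborolane | C=C(CB1OC(C)(C)C(C)(C)O1)[C@H]1CC=C(C)CC1
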